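**Retrosynthetic overview**

1. 11 ⇒ 7 + 8: Claisen–Schmidt disconnection of the enone C=C; both MOM ethers are removed in the same flask.
2. 7 ⇒ 6: O-methylation of the one remaining (ketone-chelated) phenol.
3. 6 ⇒ 5 ⇒ 4: the dihydrofuran O–C2 bond comes from 5-exo-tet opening of an (S)-prenyl epoxide (inversion gives 2R); the epoxide comes from an organocatalytic peptide-peracid epoxidation, which sets the only stereocentre.
4. 4 ⇒ 2 + 3 ⇒ 1: C-prenylation of the symmetric 4-O-MOM acylresorcinol (C3 and C5 are equivalent), made from phloroacetophenone; the MOM group leaves only the 2-OH able to close the ring.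
5. Rings: both benzene rings are bought; the dihydrofuran ring is the only ring formed (step 3).

Assumption: the sense of induction of the new peptide catalyst in step 3 cannot be predicted on paper, so one of its two enantiomers (same synthesis from antipodal amino acids) is used, whichever gives the (S)-epoxide in a first screen.

**Step 1**
Reactants: 1 1-(2,4,6-trihydroxyphenyl)ethan-1-one (phloroacetophenone)
Product: 2 1-[2,6-dihydroxy-4-(methoxymethoxy)phenyl]ethan-1-one
Conditions: MOMCl (1.05 equiv), K2CO3 (1.1 equiv), acetone, 0 °C → rt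
Reagents that add atoms: chloromethyl methyl ether (MOMCl), COCCl
Why: Williamson-type O-alkylation; the 4-OH is the most acidic hydroxyl and the only one not held in a hydrogen bond to the ketone, so one equivalent of MOMCl caps it first and leaves a symmetric acylresorcinol.

**Step 2**
Reactants: 2 1-[2,6-dihydroxy-4-(methoxymethoxy)phenyl]ethan-1-one; 3 1-bromo-3-methylbut-2-ene (prenyl bromide)
Product: 4 1-[2,6-dihydroxy-4-(methoxymethoxy)-3-(3-methylbut-2-en-1-yl)phenyl]ethan-1-one
Conditions: 3 (1.0 equiv), 10% aq KOH (1.1 equiv), 0 °C → rt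
Reagents that add atoms: none
Why: Nuclear C-prenylation (C-allylation of an acylphloroglucinol-type anion); in water the oxygens are solvated so the soft allylic bromide is attacked by ring carbon, and because C3 and C5 are equivalent by symmetry only one mono-C-prenyl isomer can form.

**Step 3**
Reactants: 4 1-[2,6-dihydroxy-4-(methoxymethoxy)-3-(3-methylbut-2-en-1-yl)phenyl]ethan-1-one
Product: 6 1-[(2R)-6-hydroxy-2-(2-hydroxypropan-2-yl)-4-(methoxymethoxy)-2,3-dihydro-1-benzofuran-7-yl]ethan-1-one, via (S)-epoxide 5 (not isolated)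
Conditions: Boc-Asp(OH)-Pro-Val-NH-CH(Me)Ph (10 mol %, using the enantiomer that gives the (S)-epoxide; Val and the amine both opposite in configuration to Asp and Pro), DMAP (10 mol %), DIC (2 equiv), 30% aq H2O2 (2.5 equiv), CH2Cl2, 0 °C, 16 h; aq Na2S2O3 wash; then K2CO3 (0.3 equiv), MeOH, 0 °C → rt
Reagents that add atoms: hydrogen peroxide, OO
Why: Proposed new method: phenol-directed aspartyl-peptide peracid epoxidation with tandem cycloetherification; DIC/DMAP/H2O2 turn the Asp side-chain acid into a transient peracid held in a β-turn, the free phenolic OH next to the prenyl group (the other OH is tied up in the ketone chelate) donates a hydrogen bond to a backbone C=O while the aryl ketone accepts one from an N–H, so one face of the electron-rich trisubstituted olefin is presented to the peracid oxygen (concerted butterfly transfer) and the (S)-epoxide forms; the neutral medium keeps the oxidation-prone acylresorcinol protonated (racemic peracids are known to epoxidise such prenyl acylphloroglucinols cleanly), and after the peroxide is destroyed catalytic K2CO3 lets the 2-phenoxide open the epoxide at the secondary carbon (5-exo-tet, SN2, inversion) to give the 2R dihydrofuran; closest known reaction types are aspartyl-peptide peracid epoxidation of allylic carbamates and of farnesol (hydroxyl-directed), and epoxidation followed by base cyclisation of ortho-prenylphenols.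

**Step 4**
Reactants: 6 1-[(2R)-6-hydroxy-2-(2-hydroxypropan-2-yl)-4-(methoxymethoxy)-2,3-dihydro-1-benzofuran-7-yl]ethan-1-one
Product: 7 1-[(2R)-2-(2-hydroxypropan-2-yl)-6-methoxy-4-(methoxymethoxy)-2,3-dihydro-1-benzofuran-7-yl]ethan-1-one
Conditions: MeI (3 equiv), K2CO3 (3 equiv), acetone, 50 °C
Reagents that add atoms: iodomethane (MeI), CI
Why: Williamson ether synthesis; K2CO3 deprotonates only the phenol, so the chelated 6-OH is methylated while the tertiary alcohol and the C2 stereocentre are untouched.

**Step 5**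
Reactants: 7 1-[(2R)-2-(2-hydroxypropan-2-yl)-6-methoxy-4-(methoxymethoxy)-2,3-dihydro-1-benzofuran-7-yl]ethan-1-one; 8 4-(methoxymethoxy)benzaldehyde
Product: 11 (2E)-1-[(2R)-4-hydroxy-2-(2-hydroxypropan-2-yl)-6-methoxy-2,3-dihydro-1-benzofuran-7-yl]-3-(4-hydroxyphenyl)prop-2-en-1-one, via aldol adduct 9 (not isolated), via bis-MOM chalcone 10 (not isolated)
Conditions: 8 (1.5 equiv), KOH (12 equiv, 50% aq), MeOH, rt, 24–48 h; then conc. HCl to ca. 3 M, 45 °C, 1–2 h
Reagents that add atoms: none
Why: Claisen–Schmidt aldol condensation (E1cB dehydration gives the E-enone, and with no free ortho-OH on the ketone no flavanone can form) followed by acid-catalysed acetal methanolysis of both MOM ethers; C2 is not enolisable and is not affected.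

**Compound list**

1 | 1-(2,4,6-trihydroxyphenyl)ethan-1-one | CC(=O)c1c(O)cc(O)cc1O | starting material
2 | 1-[2,6-dihydroxy-4-(methoxymethoxy)phenyl]ethan-1-one | CC(=O)c1c(O)cc(OCOC)cc1O | intermediate
3 | 1-bromo-3-methylbut-2-ene | CC(C)=CCBr | starting material
4 | 1-[2,6-dihydroxy-4-(methoxymethoxy)-3-(3-methylbut-2-en-1-yl)phenyl]ethan-1-one | CC(=O)c1c(O)cc(OCOC)c(CC=C(C)C)c1O | intermediate
5 | 1-[3-{[(2S)-3,3-dimethyloxiran-2-yl]methyl}-2,6-dihydroxy-4-(methoxymethoxy)phenyl]ethan-1-one | CC(=O)c1c(O)cc(OCOC)c(C[C@@H]2OC2(C)C)c1O | intermediate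
6 | 1-[(2R)-6-hydroxy-2-(2-hydroxypropan-2-yl)-4-(methoxymethoxy)-2,3-dihydro-1-benzofuran-7-yl]ethan-1-one | CC(=O)c1c(O)cc(OCOC)c2c1O[C@@H](C(C)(C)O)C2 | intermediate
7 | 1-[(2R)-2-(2-hydroxypropan-2-yl)-6-methoxy-4-(methoxymethoxy)-2,3-dihydro-1-benzofuran-7-yl]ethan-1-one | CC(=O)c1c(OC)cc(OCOC)c2c1O[C@@H](C(C)(C)O)C2 | intermediate
8 | 4-(methoxymethoxy)benzaldehyde | COCOc1ccc(C=O)cc1 | starting material
9 | 3-hydroxy-1-[(2R)-2-(2-hydroxypropan-2-yl)-6-methoxy-4-(methoxymethoxy)-2,3-dihydro-1-benzofuran-7-yl]-3-[4-(methoxymethoxy)phenyl]propan-1-one (both carbinol epimers) | COCOc1ccc(C(O)CC(=O)c2c(OC)cc(OCOC)c3c2O[C@@H](C(C)(C)O)C3)cc1 | intermediate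
10 | (2E)-1-[(2R)-2-(2-hydroxypropan-2-yl)-6-methoxy-4-(methoxymethoxy)-2,3-dihydro-1-benzofuran-7-yl]-3-[4-(methoxymethoxy)phenyl]prop-2-en-1-one | COCOc1ccc(/C=C/C(=O)c2c(OC)cc(OCOC)c3c2O[C@@H](C(C)(C)O)C3)cc1 | intermediate
11 | (2E)-1-[(2R)-4-hydroxy-2-(2-hydroxypropan-2-yl)-6-methoxy-2,3-dihydro-1-benzofuran-7-yl]-3-(4-hydroxyphenyl)prop-2-en-1-one | COc1cc(O)c2c(c1C(=O)/C=C/c1ccc(O)cc1)O[C@@H](C(C)(C)O)C2 | target

**Step count**

Total steps: 5. Longest linear sequence: 5 (1 → 2 → 4 → 6 → 7 → 11).

**Three steps most likely to fail**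

Step 3 (the proposed new step). The enantiomeric excess and sense of induction are unknown. Acid-type 6-endo opening to the chromanol and Baeyer–Villiger oxidation of the aryl ketone are possible side paths. The ee of 6 is checked by chiral HPLC, and 7 can be recrystallised if needed. The fallback uses known chemistry, sets out from 4 and comes back at 6. Both phenols are silylated (TBSCl, imidazole, DMAP, DMF, 45 °C) to give 1-[2,6-bis(tert-butyldimethylsilyloxy)-4-(methoxymethoxy)-3-(3-methylbut-2-en-1-yl)phenyl]ethan-1-one F1. Shi epoxidation with the L-fructose-derived ketone (1,2:4,5-di-O-isopropylidene-β-L-erythro-2,3-hexodiulo-2,6-pyranose, 30 mol %), KHSO5 (as 2KHSO5·KHSO4·K2SO4), K2CO3 buffer at pH 10.5, Bu4NHSO4, MeCN/dimethoxymethane/water, 0 °C, then gives 1-[2,6-bis(tert-butyldimethylsilyloxy)-3-{[(2S)-3,3-dimethyloxiran-2-yl]methyl}-4-(methoxymethoxy)phenyl]ethan-1-one F2. By the spiro transition-state model the D-fructose ketone gives the (R)-epoxide from such olefins, so the L-ketone gives (S). TBAF in THF (0 °C → rt) removes both silyl groups and the 2-phenoxide closes 5-exo-tet to 6.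

Step 2. C- versus O-alkylation and double prenylation limit the yield (about 35–50% expected). The fallback sets out from 2 and comes back at 4. O-Alkylation with tert-butyl 2-methylbut-3-en-2-yl carbonate and catalytic Pd(PPh3)4 (THF, 0 °C → rt) gives the tertiary allyl ether 1-{2-hydroxy-4-(methoxymethoxy)-6-[(2-methylbut-3-en-2-yl)oxy]phenyl}ethan-1-one F3. Heating in toluene at 110 °C triggers the aromatic Claisen rearrangement to the only free ortho carbon, which delivers the linear prenyl group of 4.

Step 5. The ketone is hindered, the sequence is telescoped, and the tertiary alcohol and the chalcone both see warm acid. The fallback sets out from 7 and comes back at 11. The single MOM ether is cleaved at the ketone stage under mild conditions (1 M HCl, MeOH, rt) to give 1-[(2R)-4-hydroxy-2-(2-hydroxypropan-2-yl)-6-methoxy-2,3-dihydro-1-benzofuran-7-yl]ethan-1-one F4. A protecting-group-free Claisen–Schmidt condensation with commercial 4-hydroxybenzaldehyde (60% aq KOH, EtOH, rt → 50 °C) and cold acidification then gives 11, so the chalcone never meets warm acid.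

**Further compounds**

F1 | step 3 | 1-[2,6-bis(tert-butyldimethylsilyloxy)-4-(methoxymethoxy)-3-(3-methylbut-2-en-1-yl)phenyl]ethan-1-one | CC(=O)c1c(O[Si](C)(C)C(C)(C)C)cc(OCOC)c(CC=C(C)C)c1O[Si](C)(C)C(C)(C)C
F2 | step 3 | 1-[2,6-bis(tert-butyldimethylsilyloxy)-3-{[(2S)-3,3-dimethyloxiran-2-yl]methyl}-4-(methoxymethoxy)phenyl]ethan-1-one | CC(=O)c1c(O[Si](C)(C)C(C)(C)C)cc(OCOC)c(C[C@@H]2OC2(C)C)c1O[Si](C)(C)C(C)(C)C
F3 | step 2 | 1-{2-hydroxy-4-(methoxymethoxy)-6-[(2-methylbut-3-en-2-yl)oxy]phenyl}ethan-1-one | CC(=O)c1c(O)cc(OCOC)cc1OC(C)(C)C=C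
F4 | step 5 | 1-[(2R)-4-hydroxy-2-(2-hydroxypropan-2-yl)-6-methoxy-2,3-dihydro-1-benzofuran-7-yl]ethan-1-one | CC(=O)c1c(OC)cc(O)c2c1O[C@@H](C(C)(C)O)C2
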